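**Retrosynthetic overview**
1. Final operations: global desilylation (O15, O4′), and before it acylation of the free 6-hydroxyl with a silyl-protected (E)-4-hydroxy-2-methylbut-2-enoic acid.
2. Ring order: the ten-membered carbocycle is closed first (C7–C8 bond), then the γ-lactone (O8–C12) in the same operation. The key step is a new chromium-catalysed, ligand-controlled macrocyclising 2-(methoxycarbonyl)allylation of an ω-formyl (Z)-2-(bromomethyl)enoate, which sets C7 and C8.
3. The allyl bromide unit (C11–C13) is built on the C7 aldehyde by vinylalumination with methyl propiolate and SN2′ bromination.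
4. The ring-cis C4=C5 olefin (C15 trans to C6) comes from (S)-glyceraldehyde acetonide (C5–C7, source of the C6 stereocentre) by bromo-Wittig olefination and Negishi sp3–sp2 coupling at C4.
5. The (E)-C1=C10 olefin comes from but-3-yn-1-ol by Zr-catalysed carboalumination and ethylene oxide opening.

Assumption and notation: the (S)-glyceraldehyde acetonide used in step 4 is taken as purchasable; positions use germacrane numbering (C1=C10 with C14 on C10; C4=C5 with C15 on C4; C6 ester carbon; C7; C8 lactone O-carbon; C9; C11=C13; C12 lactone carbonyl; side chain primed), so the target is (1(10)E,4E,6R,7R,8S), where 4E has C3 and C6 cis on the double bond.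

**Step 1**
Reactants: 1 but-3-yn-1-ol
Product: 2 1-[(but-3-yn-1-yloxy)methyl]-4-methoxybenzene
Conditions: NaH, 4-methoxybenzyl chloride, n-Bu4NI (cat.), THF/DMF, 0 → 23 °C
Reagents that add atoms: 4-methoxybenzyl chloride, COc1ccc(CCl)cc1
Why: Williamson etherification of the primary alkoxide masks O8 as a 4-methoxybenzyl ether that lasts until step 13.

**Step 2**
Reactants: 2 1-[(but-3-yn-1-yloxy)methyl]-4-methoxybenzene; 3 oxirane
Product: 6 (3E)-6-[(4-methoxybenzyl)oxy]-4-methylhex-3-en-1-ol, via alkenylalane 4 (not isolated), via lithium alanate 5 (not isolated)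
Conditions: Me3Al, Cp2ZrCl2 (25 mol %), CH2Cl2, 0 → 23 °C; volatiles removed; n-BuLi, THF/hexane, −78 → 0 °C; then 3, 0 → 23 °C; 1 N HCl, 0 °C
Reagents that add atoms: trimethylaluminium, C[Al](C)C
Why: Negishi zirconium-catalysed carboalumination adds Me (C14) and Al syn across the alkyne with Me on the internal carbon, fixing the 1(10)E geometry, and the derived alanate opens the epoxide with retention of olefin geometry.

**Step 3**
Reactants: 6 (3E)-6-[(4-methoxybenzyl)oxy]-4-methylhex-3-en-1-ol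
Product: 7 1-({[(3E)-6-iodo-3-methylhex-3-en-1-yl]oxy}methyl)-4-methoxybenzene
Conditions: I2, PPh3, imidazole, CH2Cl2, 0 °C
Reagents that add atoms: iodine, [I][I]
Why: Appel-type iodination proceeds by SN2 displacement of the primary oxyphosphonium and leaves the olefin untouched.

**Step 4**
Reactants: 8 (4S)-2,2-dimethyl-1,3-dioxolane-4-carbaldehyde; 9 ethyl (triphenylphosphoranylidene)acetate
Product: 11 ethyl (2Z)-2-bromo-3-[(4R)-2,2-dimethyl-1,3-dioxolan-4-yl]prop-2-enoate, via bromo ylide 10 (not isolated)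
Conditions: N-bromosuccinimide, CH2Cl2, −20 °C, 1 h; then 8, −20 → 23 °C
Reagents that add atoms: N-bromosuccinimide, O=C1CCC(=O)N1Br
Why: in situ bromination of the stabilised ylide followed by Wittig olefination puts the ester trans to C6 (Z-bromoenoate); the C6 stereocentre is carried over from the chiral pool under neutral conditions (the descriptor changes from S to R only through CIP priorities).

**Step 5**
Reactants: 7 1-({[(3E)-6-iodo-3-methylhex-3-en-1-yl]oxy}methyl)-4-methoxybenzene; 11 ethyl (2Z)-2-bromo-3-[(4R)-2,2-dimethyl-1,3-dioxolan-4-yl]prop-2-enoate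
Product: 13 ethyl (2E,5E)-2-{[(4R)-2,2-dimethyl-1,3-dioxolan-4-yl]methylidene}-8-[(4-methoxybenzyl)oxy]-6-methyloct-5-enoate, via alkylzinc iodide 12 (not isolated)
Conditions: Zn dust (activated with cat. BrCH2CH2Br and Me3SiCl), LiCl, THF, 40 °C; then 11, Pd(OAc)2 (3 mol %), SPhos (6 mol %), THF, 23 °C
Reagents that add atoms: none
Why: LiCl-assisted zinc insertion and Negishi sp3–sp2 coupling replace Br with retention, so C3 ends cis to C6 and the ester carbon C15 trans, which is the ring-cis C4=C5 geometry of the target.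

**Step 6**
Reactants: 13 ethyl (2E,5E)-2-{[(4R)-2,2-dimethyl-1,3-dioxolan-4-yl]methylidene}-8-[(4-methoxybenzyl)oxy]-6-methyloct-5-enoate
Product: 14 (2E,5E)-2-{[(4R)-2,2-dimethyl-1,3-dioxolan-4-yl]methylidene}-8-[(4-methoxybenzyl)oxy]-6-methyloct-5-en-1-ol
Conditions: i-Bu2AlH (2.5 equiv), CH2Cl2, −78 °C; aq. potassium sodium tartrate
Reagents that add atoms: none
Why: 1,2-reduction of the enoate by the aluminium hydride gives the allylic alcohol (O15) without touching the acetal or the benzyl-type ether.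

**Step 7**
Reactants: 14 (2E,5E)-2-{[(4R)-2,2-dimethyl-1,3-dioxolan-4-yl]methylidene}-8-[(4-methoxybenzyl)oxy]-6-methyloct-5-en-1-ol
Product: 15 tert-butyl({(2E,5E)-2-{[(4R)-2,2-dimethyl-1,3-dioxolan-4-yl]methylidene}-8-[(4-methoxybenzyl)oxy]-6-methyloct-5-en-1-yl}oxy)diphenylsilane
Conditions: t-BuPh2SiCl, imidazole, DMF, 23 °C
Reagents that add atoms: tert-butyl(chloro)diphenylsilane, CC(C)(C)[Si](Cl)(c1ccccc1)c1ccccc1
Why: imidazole-mediated silylation gives an acid-robust silyl ether on O15 that survives to the last step.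

**Step 8**
Reactants: 15 tert-butyl({(2E,5E)-2-{[(4R)-2,2-dimethyl-1,3-dioxolan-4-yl]methylidene}-8-[(4-methoxybenzyl)oxy]-6-methyloct-5-en-1-yl}oxy)diphenylsilane
Product: 16 (2R,3E,7E)-4-({[tert-butyl(diphenyl)silyl]oxy}methyl)-10-[(4-methoxybenzyl)oxy]-8-methyldeca-3,7-diene-1,2-diol
Conditions: AcOH/H2O (4:1), 23 °C
Reagents that add atoms: none
Why: mild acid hydrolysis removes the terminal acetonide; the tert-butyldiphenylsilyl and 4-methoxybenzyl ethers are stable to aqueous acetic acid.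

**Step 9**
Reactants: 16 (2R,3E,7E)-4-({[tert-butyl(diphenyl)silyl]oxy}methyl)-10-[(4-methoxybenzyl)oxy]-8-methyldeca-3,7-diene-1,2-diol
Product: 17 (2R,3E,7E)-4-({[tert-butyl(diphenyl)silyl]oxy}methyl)-10-[(4-methoxybenzyl)oxy]-8-methyl-1,2-bis[(triethylsilyl)oxy]deca-3,7-diene
Conditions: Et3SiCl (2.5 equiv), imidazole, DMF, 0 °C
Reagents that add atoms: chlorotriethylsilane, CC[Si](Cl)(CC)CC
Why: exhaustive silylation of the diol sets up the selective oxidation of the primary silyl ether and leaves O6 protected.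

**Step 10**
Reactants: 17 (2R,3E,7E)-4-({[tert-butyl(diphenyl)silyl]oxy}methyl)-10-[(4-methoxybenzyl)oxy]-8-methyl-1,2-bis[(triethylsilyl)oxy]deca-3,7-diene
Product: 18 (2R,3E,7E)-4-({[tert-butyl(diphenyl)silyl]oxy}methyl)-10-[(4-methoxybenzyl)oxy]-8-methyl-2-[(triethylsilyl)oxy]deca-3,7-dienal
Conditions: (COCl)2, DMSO, CH2Cl2, −78 → −30 °C; then Et3N, −78 → −20 °C; used crude at once
Reagents that add atoms: none
Why: under Swern conditions the primary triethylsilyl ether is converted directly into the alkoxysulfonium salt and hence the aldehyde while the secondary one is inert; the low temperature protects the allylic, α-oxygenated C6 centre.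

**Step 11**
Reactants: 18 (2R,3E,7E)-4-({[tert-butyl(diphenyl)silyl]oxy}methyl)-10-[(4-methoxybenzyl)oxy]-8-methyl-2-[(triethylsilyl)oxy]deca-3,7-dienal; 19 methyl prop-2-ynoate
Product: 21 methyl (3RS,4R,5E,9E)-6-({[tert-butyl(diphenyl)silyl]oxy}methyl)-3-hydroxy-12-[(4-methoxybenzyl)oxy]-10-methyl-2-methylidene-4-[(triethylsilyl)oxy]dodeca-5,9-dienoate, via vinylalane 20 (not isolated)
Conditions: i-Bu2AlH, N-methylmorpholine N-oxide, THF, 0 °C (19 → 20); then 18, 0 → 23 °C; aq. potassium sodium tartrate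
Reagents that add atoms: none
Why: hydroalumination of the propiolate gives the α-aluminated acrylate, which adds 1,2 to the aldehyde (a Morita–Baylis–Hillman-type adduct made without amine base, so C6 is not epimerised); the new carbinol configuration is irrelevant because step 12 removes it.

**Step 12**
Reactants: 21 methyl (3RS,4R,5E,9E)-6-({[tert-butyl(diphenyl)silyl]oxy}methyl)-3-hydroxy-12-[(4-methoxybenzyl)oxy]-10-methyl-2-methylidene-4-[(triethylsilyl)oxy]dodeca-5,9-dienoate
Product: 22 methyl (2Z,4R,5E,9E)-2-(bromomethyl)-6-({[tert-butyl(diphenyl)silyl]oxy}methyl)-12-[(4-methoxybenzyl)oxy]-10-methyl-4-[(triethylsilyl)oxy]dodeca-2,5,9-trienoate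
Conditions: N-bromosuccinimide, Me2S, CH2Cl2, 0 → 23 °C
Reagents that add atoms: N-bromosuccinimide, O=C1CCC(=O)N1Br
Why: Corey–Kim-type activation of the allylic alcohol and SN2′ attack of bromide give the thermodynamically preferred (Z)-2-(bromomethyl)enoate with C6 trans to the ester.

**Step 13**
Reactants: 22 methyl (2Z,4R,5E,9E)-2-(bromomethyl)-6-({[tert-butyl(diphenyl)silyl]oxy}methyl)-12-[(4-methoxybenzyl)oxy]-10-methyl-4-[(triethylsilyl)oxy]dodeca-2,5,9-trienoate
Product: 23 methyl (2Z,4R,5E,9E)-2-(bromomethyl)-6-({[tert-butyl(diphenyl)silyl]oxy}methyl)-12-hydroxy-10-methyl-4-[(triethylsilyl)oxy]dodeca-2,5,9-trienoate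
Conditions: DDQ, CH2Cl2/pH 7 phosphate buffer (10:1), 0 °C
Reagents that add atoms: none
Why: oxidative cleavage of the 4-methoxybenzyl ether under buffered conditions frees O8 while the silyl ethers and the allylic bromide are unaffected.

**Step 14**
Reactants: 23 methyl (2Z,4R,5E,9E)-2-(bromomethyl)-6-({[tert-butyl(diphenyl)silyl]oxy}methyl)-12-hydroxy-10-methyl-4-[(triethylsilyl)oxy]dodeca-2,5,9-trienoate
Product: 24 methyl (2Z,4R,5E,9E)-2-(bromomethyl)-6-({[tert-butyl(diphenyl)silyl]oxy}methyl)-10-methyl-12-oxo-4-[(triethylsilyl)oxy]dodeca-2,5,9-trienoate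
Conditions: Dess–Martin periodinane, NaHCO3, CH2Cl2, 0 °C; filtered through buffered silica and used at once
Reagents that add atoms: none
Why: buffered Dess–Martin oxidation gives the β,γ-unsaturated aldehyde without migration of the C1=C10 double bond into conjugation.

**Step 15**
Reactants: 24 methyl (2Z,4R,5E,9E)-2-(bromomethyl)-6-({[tert-butyl(diphenyl)silyl]oxy}methyl)-10-methyl-12-oxo-4-[(triethylsilyl)oxy]dodeca-2,5,9-trienoate
Product: 27 (1(10)E,4E,6R,7R,8S)-15-[(tert-butyldiphenylsilyl)oxy]-6-[(triethylsilyl)oxy]germacra-1(10),4,11(13)-trien-12,8-olide, via trimethylsilyl ether 25 (not isolated), via hydroxy ester 26 (not isolated)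
Conditions: CrCl2 (15 mol %), 3,6-diphenyl-1,8-bis(4-isopropyl-4,5-dihydrooxazol-2-yl)-9H-carbazole (18 mol %, enantiomer chosen for the 8S product), Mn powder (3 equiv), Me3SiCl (2 equiv), i-Pr2NEt (30 mol %), THF, 23 °C, 24 added by syringe pump over 12 h (final 2 mmol/L); then aq. citric acid/THF, 0 °C; then PPTS (10 mol %), CH2Cl2, 23 °C
Reagents that add atoms: none
Why: Proposed new method: a ligand-controlled, chromium-catalysed macrocyclising 2-(methoxycarbonyl)allylation (a catalytic asymmetric intramolecular Nozaki–Hiyama–Kishi/Barbier reaction) that closes the ten-membered carbocycle. Divalent chromium, regenerated from trivalent chromium by Mn, inserts into the allylic C13–Br bond. The allyl–trivalent-chromium species, which tolerates the δ-silyloxy group, equilibrates by 1,3-metallotropy and adds through its γ-carbon C7 to the tethered aldehyde in a closed six-membered chair transition state on the N,N,N-ligated metal. The chiral ligand blocks the Si face of C8 so that C7 bonds to the Re face (8S), and the ring-constrained chair delivers the 7,8-anti adduct (7R), which fixes C7 relative to the existing C6 centre. Me3SiCl releases the catalyst, and after desilylation only O8 is free (O6 stays silylated) and lactonises onto C12 to the trans-fused α-methylene lactone. The closest known reactions are the intermolecular chromium-catalysed enantioselective 2-(alkoxycarbonyl)allylation of aldehydes and the stoichiometric, substrate-controlled CrCl2 Barbier closure of germacranolide rings; catalyst-controlled closure of a ten-membered ring with a γ-branched acrylate-derived allyl unit has not been shown.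

**Step 16**
Reactants: 27 (1(10)E,4E,6R,7R,8S)-15-[(tert-butyldiphenylsilyl)oxy]-6-[(triethylsilyl)oxy]germacra-1(10),4,11(13)-trien-12,8-olide
Product: 28 (1(10)E,4E,6R,7S,8S)-15-[(tert-butyldiphenylsilyl)oxy]-6-hydroxygermacra-1(10),4,11(13)-trien-12,8-olide
Conditions: HF·pyridine, pyridine, THF, 0 °C
Reagents that add atoms: none
Why: buffered fluoride cleaves the secondary triethylsilyl ether far faster than the primary tert-butyldiphenylsilyl ether, and the non-basic medium avoids translactonisation to O6 (the 7S label arises only from a CIP priority change; no centre is touched).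

**Step 17**
Reactants: 29 {[tert-butyl(dimethyl)silyl]oxy}acetaldehyde; 30 ethyl 2-(triphenylphosphoranylidene)propanoate
Product: 31 ethyl (2E)-4-{[tert-butyl(dimethyl)silyl]oxy}-2-methylbut-2-enoate
Conditions: CH2Cl2, 23 °C
Reagents that add atoms: none
Why: Wittig olefination with the α-methyl stabilised ylide is E-selective (ester trans to C3′), giving the tiglate-type geometry of the side chain.

**Step 18**
Reactants: 31 ethyl (2E)-4-{[tert-butyl(dimethyl)silyl]oxy}-2-methylbut-2-enoate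
Product: 32 (2E)-4-{[tert-butyl(dimethyl)silyl]oxy}-2-methylbut-2-enoic acid
Conditions: LiOH·H2O, THF/MeOH/H2O, 23 °C; then 1 N HCl to pH 4, 0 °C
Reagents that add atoms: lithium hydroxide, [Li+].[OH-]
Why: saponification of the ethyl ester leaves the primary silyl ether and the E-olefin intact.

**Step 19**
Reactants: 28 (1(10)E,4E,6R,7S,8S)-15-[(tert-butyldiphenylsilyl)oxy]-6-hydroxygermacra-1(10),4,11(13)-trien-12,8-olide; 32 (2E)-4-{[tert-butyl(dimethyl)silyl]oxy}-2-methylbut-2-enoic acid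
Product: 33 (1(10)E,4E,6R,7R,8S)-15-[(tert-butyldiphenylsilyl)oxy]-6-{[(2E)-4-{[tert-butyl(dimethyl)silyl]oxy}-2-methylbut-2-enoyl]oxy}germacra-1(10),4,11(13)-trien-12,8-olide
Conditions: 2-methyl-6-nitrobenzoic anhydride, Et3N, DMAP, CH2Cl2, 23 °C
Reagents that add atoms: none
Why: Shiina esterification (mixed anhydride, DMAP acyl transfer) acylates the hindered allylic 6-hydroxyl with retention at C6 and without generating an alkoxide that could translactonise.

**Step 20**
Reactants: 33 (1(10)E,4E,6R,7R,8S)-15-[(tert-butyldiphenylsilyl)oxy]-6-{[(2E)-4-{[tert-butyl(dimethyl)silyl]oxy}-2-methylbut-2-enoyl]oxy}germacra-1(10),4,11(13)-trien-12,8-olide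
Product: 34 CNP0344932.2, [(3aR,4R,5E,9E,11aS)-6-(hydroxymethyl)-10-methyl-3-methylidene-2-oxo-2,3,3a,4,7,8,11,11a-octahydrocyclodeca[b]furan-4-yl] (2E)-4-hydroxy-2-methylbut-2-enoate
Conditions: HF·pyridine, pyridine, THF, 0 → 23 °C
Reagents that add atoms: none
Why: fluoride-mediated global desilylation frees O15 and O4′; the α-methylene lactone and the allylic ester are stable to buffered HF, and O15 is trans to C6 across C4=C5 so acyl migration is not possible.

**Compound list**
1 | but-3-yn-1-ol | C#CCCO | starting material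
2 | 1-[(but-3-yn-1-yloxy)methyl]-4-methoxybenzene | C#CCCOCc1ccc(OC)cc1 | intermediate
3 | oxirane (ethylene oxide) | C1CO1 | starting material
4 | dimethyl[(1E)-4-[(4-methoxybenzyl)oxy]-2-methylbut-1-en-1-yl]alumane | C[Al](C)/C=C(\C)CCOCc1ccc(OC)cc1 | intermediate
5 | lithium butyl(dimethyl)[(1E)-4-[(4-methoxybenzyl)oxy]-2-methylbut-1-en-1-yl]aluminate | [Li+].CCCC[Al-](C)(C)/C=C(\C)CCOCc1ccc(OC)cc1 | intermediate
6 | (3E)-6-[(4-methoxybenzyl)oxy]-4-methylhex-3-en-1-ol | OCC/C=C(\C)CCOCc1ccc(OC)cc1 | intermediate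
7 | 1-({[(3E)-6-iodo-3-methylhex-3-en-1-yl]oxy}methyl)-4-methoxybenzene | ICC/C=C(\C)CCOCc1ccc(OC)cc1 | intermediate
8 | (4S)-2,2-dimethyl-1,3-dioxolane-4-carbaldehyde | O=C[C@@H]1COC(C)(C)O1 | starting material
9 | ethyl (triphenylphosphoranylidene)acetate | CCOC(=O)C=P(c1ccccc1)(c1ccccc1)c1ccccc1 | starting material
10 | ethyl bromo(triphenylphosphoranylidene)acetate | CCOC(=O)C(Br)=P(c1ccccc1)(c1ccccc1)c1ccccc1 | intermediate
11 | ethyl (2Z)-2-bromo-3-[(4R)-2,2-dimethyl-1,3-dioxolan-4-yl]prop-2-enoate | CCOC(=O)/C(Br)=C/[C@@H]1COC(C)(C)O1 | intermediate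
12 | iodo[(3E)-6-[(4-methoxybenzyl)oxy]-4-methylhex-3-en-1-yl]zinc | I[Zn]CC/C=C(\C)CCOCc1ccc(OC)cc1 | intermediate
13 | ethyl (2E,5E)-2-{[(4R)-2,2-dimethyl-1,3-dioxolan-4-yl]methylidene}-8-[(4-methoxybenzyl)oxy]-6-methyloct-5-enoate | CCOC(=O)/C(CC/C=C(\C)CCOCc1ccc(OC)cc1)=C/[C@@H]1COC(C)(C)O1 | intermediate
14 | (2E,5E)-2-{[(4R)-2,2-dimethyl-1,3-dioxolan-4-yl]methylidene}-8-[(4-methoxybenzyl)oxy]-6-methyloct-5-en-1-ol | OC/C(CC/C=C(\C)CCOCc1ccc(OC)cc1)=C/[C@@H]1COC(C)(C)O1 | intermediate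
15 | tert-butyl({(2E,5E)-2-{[(4R)-2,2-dimethyl-1,3-dioxolan-4-yl]methylidene}-8-[(4-methoxybenzyl)oxy]-6-methyloct-5-en-1-yl}oxy)diphenylsilane | CC(C)(C)[Si](OC/C(CC/C=C(\C)CCOCc1ccc(OC)cc1)=C/[C@@H]1COC(C)(C)O1)(c1ccccc1)c1ccccc1 | intermediate
16 | (2R,3E,7E)-4-({[tert-butyl(diphenyl)silyl]oxy}methyl)-10-[(4-methoxybenzyl)oxy]-8-methyldeca-3,7-diene-1,2-diol | CC(C)(C)[Si](OC/C(CC/C=C(\C)CCOCc1ccc(OC)cc1)=C/[C@@H](O)CO)(c1ccccc1)c1ccccc1 | intermediate
17 | (2R,3E,7E)-4-({[tert-butyl(diphenyl)silyl]oxy}methyl)-10-[(4-methoxybenzyl)oxy]-8-methyl-1,2-bis[(triethylsilyl)oxy]deca-3,7-diene | CC(C)(C)[Si](OC/C(CC/C=C(\C)CCOCc1ccc(OC)cc1)=C/[C@@H](O[Si](CC)(CC)CC)CO[Si](CC)(CC)CC)(c1ccccc1)c1ccccc1 | intermediate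
18 | (2R,3E,7E)-4-({[tert-butyl(diphenyl)silyl]oxy}methyl)-10-[(4-methoxybenzyl)oxy]-8-methyl-2-[(triethylsilyl)oxy]deca-3,7-dienal | CC(C)(C)[Si](OC/C(CC/C=C(\C)CCOCc1ccc(OC)cc1)=C/[C@@H](O[Si](CC)(CC)CC)C=O)(c1ccccc1)c1ccccc1 | intermediate
19 | methyl prop-2-ynoate | C#CC(=O)OC | starting material
20 | methyl 2-[bis(2-methylpropyl)alumanyl]prop-2-enoate | C=C(C(=O)OC)[Al](CC(C)C)CC(C)C | intermediate
21 | methyl (3RS,4R,5E,9E)-6-({[tert-butyl(diphenyl)silyl]oxy}methyl)-3-hydroxy-12-[(4-methoxybenzyl)oxy]-10-methyl-2-methylidene-4-[(triethylsilyl)oxy]dodeca-5,9-dienoate | CC(C)(C)[Si](OC/C(CC/C=C(\C)CCOCc1ccc(OC)cc1)=C/[C@@H](O[Si](CC)(CC)CC)C(O)C(=C)C(=O)OC)(c1ccccc1)c1ccccc1 | intermediate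
22 | methyl (2Z,4R,5E,9E)-2-(bromomethyl)-6-({[tert-butyl(diphenyl)silyl]oxy}methyl)-12-[(4-methoxybenzyl)oxy]-10-methyl-4-[(triethylsilyl)oxy]dodeca-2,5,9-trienoate | CC(C)(C)[Si](OC/C(CC/C=C(\C)CCOCc1ccc(OC)cc1)=C/[C@@H](O[Si](CC)(CC)CC)/C=C(\CBr)C(=O)OC)(c1ccccc1)c1ccccc1 | intermediate
23 | methyl (2Z,4R,5E,9E)-2-(bromomethyl)-6-({[tert-butyl(diphenyl)silyl]oxy}methyl)-12-hydroxy-10-methyl-4-[(triethylsilyl)oxy]dodeca-2,5,9-trienoate | CC(C)(C)[Si](OC/C(CC/C=C(\C)CCO)=C/[C@@H](O[Si](CC)(CC)CC)/C=C(\CBr)C(=O)OC)(c1ccccc1)c1ccccc1 | intermediate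
24 | methyl (2Z,4R,5E,9E)-2-(bromomethyl)-6-({[tert-butyl(diphenyl)silyl]oxy}methyl)-10-methyl-12-oxo-4-[(triethylsilyl)oxy]dodeca-2,5,9-trienoate | CC(C)(C)[Si](OC/C(CC/C=C(\C)CC=O)=C/[C@@H](O[Si](CC)(CC)CC)/C=C(\CBr)C(=O)OC)(c1ccccc1)c1ccccc1 | intermediate
25 | methyl (1(10)E,4E,6R,7R,8S)-15-[(tert-butyldiphenylsilyl)oxy]-6-[(triethylsilyl)oxy]-8-[(trimethylsilyl)oxy]germacra-1(10),4,11(13)-trien-12-oate | C[Si](C)(C)O[C@H]1C/C(C)=C/CC/C(CO[Si](c2ccccc2)(c2ccccc2)C(C)(C)C)=C\[C@@H](O[Si](CC)(CC)CC)[C@@H]1C(=C)C(=O)OC | intermediate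
26 | methyl (1(10)E,4E,6R,7R,8S)-15-[(tert-butyldiphenylsilyl)oxy]-8-hydroxy-6-[(triethylsilyl)oxy]germacra-1(10),4,11(13)-trien-12-oate | O[C@H]1C/C(C)=C/CC/C(CO[Si](c2ccccc2)(c2ccccc2)C(C)(C)C)=C\[C@@H](O[Si](CC)(CC)CC)[C@@H]1C(=C)C(=O)OC | intermediate
27 | (1(10)E,4E,6R,7R,8S)-15-[(tert-butyldiphenylsilyl)oxy]-6-[(triethylsilyl)oxy]germacra-1(10),4,11(13)-trien-12,8-olide | C=C1C(=O)O[C@H]2C/C(C)=C/CC/C(CO[Si](c3ccccc3)(c3ccccc3)C(C)(C)C)=C\[C@@H](O[Si](CC)(CC)CC)[C@H]12 | intermediate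
28 | (1(10)E,4E,6R,7S,8S)-15-[(tert-butyldiphenylsilyl)oxy]-6-hydroxygermacra-1(10),4,11(13)-trien-12,8-olide | C=C1C(=O)O[C@H]2C/C(C)=C/CC/C(CO[Si](c3ccccc3)(c3ccccc3)C(C)(C)C)=C\[C@@H](O)[C@H]12 | intermediate
29 | {[tert-butyl(dimethyl)silyl]oxy}acetaldehyde | CC(C)(C)[Si](C)(C)OCC=O | starting material
30 | ethyl 2-(triphenylphosphoranylidene)propanoate | CCOC(=O)C(C)=P(c1ccccc1)(c1ccccc1)c1ccccc1 | starting material
31 | ethyl (2E)-4-{[tert-butyl(dimethyl)silyl]oxy}-2-methylbut-2-enoate | CCOC(=O)/C(C)=C/CO[Si](C)(C)C(C)(C)C | intermediate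
32 | (2E)-4-{[tert-butyl(dimethyl)silyl]oxy}-2-methylbut-2-enoic acid | OC(=O)/C(C)=C/CO[Si](C)(C)C(C)(C)C | intermediate
33 | (1(10)E,4E,6R,7R,8S)-15-[(tert-butyldiphenylsilyl)oxy]-6-{[(2E)-4-{[tert-butyl(dimethyl)silyl]oxy}-2-methylbut-2-enoyl]oxy}germacra-1(10),4,11(13)-trien-12,8-olide | C=C1C(=O)O[C@H]2C/C(C)=C/CC/C(CO[Si](c3ccccc3)(c3ccccc3)C(C)(C)C)=C\[C@@H](OC(=O)/C(C)=C/CO[Si](C)(C)C(C)(C)C)[C@H]12 | intermediate
34 | CNP0344932.2, [(3aR,4R,5E,9E,11aS)-6-(hydroxymethyl)-10-methyl-3-methylidene-2-oxo-2,3,3a,4,7,8,11,11a-octahydrocyclodeca[b]furan-4-yl] (2E)-4-hydroxy-2-methylbut-2-enoate | C=C1C(=O)O[C@H]2C/C(C)=C/CC/C(CO)=C\[C@@H](OC(=O)/C(C)=C/CO)[C@H]12 | target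

**Totals**
Total step count: 20. Longest linear sequence: 17 steps (steps 1–3, 5–16, 19, 20 from but-3-yn-1-ol).

**Steps most likely to fail, with fallbacks**

Step 15 (the proposed new macrocyclisation). The risks are oligomerisation, conjugation of the β,γ-unsaturated aldehyde before ring closure, and a mismatch between the ligand and the C6 silyloxy centre that gives the wrong C7/C8 pair. The fallback uses only known chemistry and replaces catalyst control by substrate control plus a stereochemical correction. It sets out from 24: stoichiometric CrCl2 in THF at high dilution without ligand (the established macrocyclic Barbier closure of germacranolide rings) is applied. Any 7,8-anti adduct lactonises directly to 27. The 7,8-syn adduct that (Z)-2-(bromomethyl)enoates normally give lactonises to the cis-fused epimer (1(10)E,4E,6R,7R,8R)-15-[(tert-butyldiphenylsilyl)oxy]-6-[(triethylsilyl)oxy]germacra-1(10),4,11(13)-trien-12,8-olide F1. This is opened with LiOH in THF/H2O to (1(10)E,4E,6R,7R,8R)-15-[(tert-butyldiphenylsilyl)oxy]-8-hydroxy-6-[(triethylsilyl)oxy]germacra-1(10),4,11(13)-trien-12-oic acid F2 (acidified only to pH 5 at 0 °C and used at once). Mitsunobu lactonisation (PPh3, diisopropyl azodicarboxylate, THF, high dilution) then closes the carboxylate onto C8 with inversion, and the route is rejoined at 27. In this fallback the sense at C7 rests on the C6 stereocentre, which is not guaranteed.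

Step 5 (Negishi sp3–sp2 coupling). The risks are sluggish zinc insertion, protodezincation or homocoupling, and loss of olefin geometry at the bromoenoate. The fallback changes the bond construction: the C3–C4 bond is made by enolate alkylation and C4=C5 by olefination. It sets out from 7: the sodium salt of triethyl phosphonoacetate (NaH, DMF, 60 °C) is alkylated with 7 to give ethyl (5E)-2-(diethoxyphosphoryl)-8-[(4-methoxybenzyl)oxy]-6-methyloct-5-enoate F3. Horner–Wadsworth–Emmons reaction of F3 with aldehyde 8 (NaH, THF, 0 °C) and removal of the minor (2Z) isomer by chromatography rejoin the route at 13, bypassing 11 and 12.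

Step 19 (acylation of the hindered 6-hydroxyl next to the lactone). The risks are slow acylation, translactonisation to the 12,6-olide, and conjugate addition of DMAP to the methylene lactone. The fallback attaches a small, reactive acid first and builds the side-chain double bond afterwards. It sets out from 28: esterification with commercial 2-(diethoxyphosphoryl)propanoic acid (N,N′-dicyclohexylcarbodiimide, cat. DMAP, CH2Cl2, 0 °C) gives (1(10)E,4E,6R,7R,8S)-15-[(tert-butyldiphenylsilyl)oxy]-6-{[2-(diethoxyphosphoryl)propanoyl]oxy}germacra-1(10),4,11(13)-trien-12,8-olide F4. Horner–Wadsworth–Emmons reaction of F4 with aldehyde 29 (LiCl, i-Pr2NEt, MeCN, 23 °C) gives the (E)-enoate and rejoins the route at 33.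

**Further compounds**
F1 | step 15 | (1(10)E,4E,6R,7R,8R)-15-[(tert-butyldiphenylsilyl)oxy]-6-[(triethylsilyl)oxy]germacra-1(10),4,11(13)-trien-12,8-olide (cis-fused 8-epimer of 27) | C=C1C(=O)O[C@@H]2C/C(C)=C/CC/C(CO[Si](c3ccccc3)(c3ccccc3)C(C)(C)C)=C\[C@@H](O[Si](CC)(CC)CC)[C@H]12
F2 | step 15 | (1(10)E,4E,6R,7R,8R)-15-[(tert-butyldiphenylsilyl)oxy]-8-hydroxy-6-[(triethylsilyl)oxy]germacra-1(10),4,11(13)-trien-12-oic acid | O[C@@H]1C/C(C)=C/CC/C(CO[Si](c2ccccc2)(c2ccccc2)C(C)(C)C)=C\[C@@H](O[Si](CC)(CC)CC)[C@@H]1C(=C)C(=O)O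
F3 | step 5 | ethyl (5E)-2-(diethoxyphosphoryl)-8-[(4-methoxybenzyl)oxy]-6-methyloct-5-enoate | CCOC(=O)C(CC/C=C(\C)CCOCc1ccc(OC)cc1)P(=O)(OCC)OCC
F4 | step 19 | (1(10)E,4E,6R,7R,8S)-15-[(tert-butyldiphenylsilyl)oxy]-6-{[2-(diethoxyphosphoryl)propanoyl]oxy}germacra-1(10),4,11(13)-trien-12,8-olide | C=C1C(=O)O[C@H]2C/C(C)=C/CC/C(CO[Si](c3ccccc3)(c3ccccc3)C(C)(C)C)=C\[C@@H](OC(=O)C(C)P(=O)(OCC)OCC)[C@H]12
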